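Assumption: locants C1–C20 and C7′ follow the geranylfarnesyl chain (the target is 14R,15R in this numbering); the sense of induction of the chiral acid in step 5 cannot be predicted, so one calibration run settles the choice between its equally available mirror images.

## Retrosynthetic overview

1. Pieces: neryl acetate 1 (C1–C6 with the 2Z olefin) is cut through ozonide 2 to aldehyde 3; ylide 4, brominated in the flask to 5, adds C7 and C7′ and gives bromoenoate 6; farnesyl bromide 7 (C9–C20) gets C8 from diborylmethane 8 to give boronate 9.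
2. The C7–C8 bond comes from an sp2–sp3 Suzuki coupling of 6 with 9 (ester acetate 10); the acetate is removed in the same flask to give the acyclic hydroxy ester 11, a (2Z,6E,10E,14E) geranylfarnesol oxidised at C7′.
3. Ring formation (one ring, 14-membered, formed once, in the penultimate step): the C1 allylic alcohol of 11 is ionised, the 14E olefin attacks the allyl cation through C14, and water takes the C15 cation anti, giving 12 with both stereocentres set together under a chiral confined acid. The C7′ ester keeps the C6=C7 olefin out of the cyclisation.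
4. Ester reduction of 12 gives target 13; in short 13 ⇒ 12 ⇒ 11 ⇒ 6 + 9 ⇒ 1, 4, 7, 8.

## Route

Step 1
Reactants: 1 neryl acetate [(2Z)-3,7-dimethylocta-2,6-dien-1-yl acetate]
Product: 3 (2Z)-3-methyl-6-oxohex-2-en-1-yl acetate, via ozonide 2 (not isolated)
Conditions: O3 (1.0 equiv, Sudan Red 7B end point), CH2Cl2, −78 °C; then Me2S, −78 °C → rt
Reagents that add atoms: ozone, O=[O+][O-]
Why: Regioselective ozonolysis, in which electrophilic ozone cleaves the electron-rich trisubstituted 6,7-olefin much faster than the 2,3-olefin deactivated by the allylic acetate, and reductive work-up of the ozonide leaves the Z-olefin and the acetate untouched (no stereocentre is formed).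

Step 2
Reactants: 3 (2Z)-3-methyl-6-oxohex-2-en-1-yl acetate; 4 methyl (triphenylphosphoranylidene)acetate
Product: 6 methyl (2Z,6Z)-8-acetoxy-2-bromo-6-methylocta-2,6-dienoate, via bromo ylide 5 (not isolated)
Conditions: 4 (1.2 equiv), NBS (1.2 equiv), CH2Cl2, −20 °C; then 3, −20 °C → rt
Reagents that add atoms: N-bromosuccinimide, O=C1CCC(=O)N1Br
Why: One-pot ylide bromination and Wittig olefination, in which the ester-stabilised bromo ylide places the alkyl chain trans to CO2CH3 and so gives the (2Z)-bromoenoate whose geometry becomes the chain-cis C6=C7 olefin of the target.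

Step 3
Reactants: 7 (2E,6E)-farnesyl bromide [(2E,6E)-1-bromo-3,7,11-trimethyldodeca-2,6,10-triene]; 8 bis(4,4,5,5-tetramethyl-1,3,2-dioxaborolan-2-yl)methane
Product: 9 4,4,5,5-tetramethyl-2-[(3E,7E)-4,8,12-trimethyltrideca-3,7,11-trien-1-yl]-1,3,2-dioxaborolane (homofarnesyl pinacol boronate)
Conditions: 8 (1.5 equiv), NaOtBu (1.4 equiv), THF, rt, 10 min; then 7, 0 °C → rt
Reagents that add atoms: none
Why: Alkoxide-promoted deborylative alkylation of a geminal bis(boronate), in which tert-butoxide adds to one boron and the released boron-stabilised carbanion displaces the primary allylic bromide by SN2 at the CH2 carbon, installing C8 with a boron handle and leaving both E-olefins unchanged.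

Step 4
Reactants: 6 methyl (2Z,6Z)-8-acetoxy-2-bromo-6-methylocta-2,6-dienoate; 9 homofarnesyl pinacol boronate
Product: 11 methyl (2E,6Z)-8-hydroxy-6-methyl-2-[(3E,7E)-4,8,12-trimethyltrideca-3,7,11-trien-1-yl]octa-2,6-dienoate, via acetate 10 (not isolated)
Conditions: Pd(OAc)2 (5 mol%), RuPhos (2-dicyclohexylphosphino-2′,6′-diisopropoxybiphenyl, 10 mol%), K3PO4 (3 equiv), toluene/H2O 10:1, 80 °C; then MeOH, K2CO3 (cat.), rt
Reagents that add atoms: none
Why: sp2–sp3 Suzuki–Miyaura coupling, in which oxidative addition of zerovalent palladium into the activated vinyl C–Br bond and reductive elimination both go with retention so that the homofarnesyl group replaces bromine cis to the C5 chain (2E-enoate), followed by base-catalysed transesterification that finishes the removal of the allylic acetate already begun by the aqueous base while the hindered conjugated methyl ester stays.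

Step 5
Reactants: 11 methyl (2E,6Z)-8-hydroxy-6-methyl-2-[(3E,7E)-4,8,12-trimethyltrideca-3,7,11-trien-1-yl]octa-2,6-dienoate
Product: 12 methyl (1E,5Z,8R,11E)-8-[(2R)-2-hydroxy-6-methylhept-5-en-2-yl]-5,11-dimethylcyclotetradeca-1,5,11-triene-1-carboxylate (ring numbered from the ester-bearing carbon; this is the target with CO2CH3 in place of CH2OH)
Conditions: HN[P(=NSO2CF3)(O2C20H10Ar2)]2 (Ar = 3,5-(CF3)2C6H3; 10 mol%; the enantiomer that furnishes the (14R,15R)-alcohol), H2O (5 equiv), (CF3)2CHOH/CH2Cl2 1:4, slow addition to 1 mM, −20 °C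
Reagents that add atoms: water, O
Why: Proposed new method: the confined acid protonates the primary allylic alcohol in the fluoroalcohol medium and loss of water gives the (2Z)-configured C1–C3 allyl cation as a contact ion pair with the chiral imidodiphosphorimidate anion; because the C6=C7 olefin is switched off by its ester (no six-membered ring), the chain folds and the 14E olefin attacks C1 through C14 while water adds to the developing C15 cation from the opposite face, so that anti addition across the E-olefin gives the 14R*,15R* pair directly and the chiral pocket selects the olefin face (14R,15R), with 14-membered closure expected to be preferred over the strained 10-membered and the entropically poorer 18-membered alternatives; the closest known reaction types are enantioselective cation–olefin polyene cyclisations catalysed by confined imidodiphosphorimidate acids in fluorinated alcohols, Brønsted-acid tail-to-head cyclisations of allylic alcohols and acetates, and the Lewis-acid cation–olefin macrocyclisation of geranylgeranyl-type acyl chlorides to 14-membered cembranoids.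

Step 6
Reactants: 12 macrocyclic hydroxy ester
Product: 13 (2R)-2-[(1R,3Z,7E,11E)-8-(hydroxymethyl)-4,12-dimethylcyclotetradeca-3,7,11-trien-1-yl]-6-methylhept-5-en-2-ol (target)
Conditions: (i-Bu)2AlH (4 equiv), CH2Cl2, −78 → 0 °C; aq. KNaC4H4O6
Reagents that add atoms: none
Why: 1,2-Reduction of the α,β-unsaturated methyl ester by diisobutylaluminium hydride (excess to cover the aluminium alkoxide of the tertiary alcohol) gives the primary allylic alcohol without touching the isolated olefins or the two stereocentres.

## Compound list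

1 | neryl acetate, (2Z)-3,7-dimethylocta-2,6-dien-1-yl acetate | CC(=O)OC/C=C(/C)CCC=C(C)C | starting material
2 | (2Z)-5-(5,5-dimethyl-1,2,4-trioxolan-3-yl)-3-methylpent-2-en-1-yl acetate (secondary ozonide, racemic) | CC(=O)OC/C=C(/C)CCC1OOC(C)(C)O1 | intermediate
3 | (2Z)-3-methyl-6-oxohex-2-en-1-yl acetate | CC(=O)OC/C=C(/C)CCC=O | intermediate
4 | methyl (triphenylphosphoranylidene)acetate | COC(=O)C=P(c1ccccc1)(c1ccccc1)c1ccccc1 | starting material
5 | methyl bromo(triphenylphosphoranylidene)acetate | COC(=O)C(Br)=P(c1ccccc1)(c1ccccc1)c1ccccc1 | intermediate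
6 | methyl (2Z,6Z)-8-acetoxy-2-bromo-6-methylocta-2,6-dienoate | CC(=O)OC/C=C(/C)CC/C=C(/C(=O)OC)Br | intermediate
7 | (2E,6E)-farnesyl bromide | BrC/C=C(\C)CC/C=C(\C)CCC=C(C)C | starting material
8 | bis(4,4,5,5-tetramethyl-1,3,2-dioxaborolan-2-yl)methane | CC1(C)OB(CB2OC(C)(C)C(C)(C)O2)OC1(C)C | starting material
9 | 4,4,5,5-tetramethyl-2-[(3E,7E)-4,8,12-trimethyltrideca-3,7,11-trien-1-yl]-1,3,2-dioxaborolane | CC1(C)OB(CC/C=C(\C)CC/C=C(\C)CCC=C(C)C)OC1(C)C | intermediate
10 | methyl (2E,6Z)-8-acetoxy-6-methyl-2-[(3E,7E)-4,8,12-trimethyltrideca-3,7,11-trien-1-yl]octa-2,6-dienoate | CC(=O)OC/C=C(/C)CC/C=C(/C(=O)OC)CC/C=C(\C)CC/C=C(\C)CCC=C(C)C | intermediate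
11 | methyl (2E,6Z)-8-hydroxy-6-methyl-2-[(3E,7E)-4,8,12-trimethyltrideca-3,7,11-trien-1-yl]octa-2,6-dienoate | OC/C=C(/C)CC/C=C(/C(=O)OC)CC/C=C(\C)CC/C=C(\C)CCC=C(C)C | intermediate
12 | methyl (1E,5Z,8R,11E)-8-[(2R)-2-hydroxy-6-methylhept-5-en-2-yl]-5,11-dimethylcyclotetradeca-1,5,11-triene-1-carboxylate | CC(C)=CCC[C@@](C)(O)[C@H]1C/C=C(/C)CC/C=C(/C(=O)OC)CC/C=C(\C)CC1 | intermediate
13 | (2R)-2-[(1R,3Z,7E,11E)-8-(hydroxymethyl)-4,12-dimethylcyclotetradeca-3,7,11-trien-1-yl]-6-methylhept-5-en-2-ol | CC(C)=CCC[C@@](C)(O)[C@H]1C/C=C(/C)CC/C=C(/CO)CC/C=C(\C)CC1 | target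

## Step count and risks

Total steps: 6. Longest linear sequence: 5 (steps 1, 2, 4, 5, 6; step 3 is the side branch).

**Step 5 (the most likely to fail).** The ion pair can close to 18- or 10-membered rings, the C15 cation can eliminate instead of taking water, and the 2Z geometry can erode through the tertiary allylic isomer of 11. Anti capture can leak to syn, and the enantio-induction can be weak. The fallback sets out from 11 and comes back at 12. It generates the cation from a stoichiometric leaving group without a chiral catalyst and obtains the single enantiomer by resolution; it does not cure ring-size selectivity, so ring-size isomers are still removed by chromatography. Compound 11 is phosphorylated with ClP(O)(OEt)2 and pyridine in CH2Cl2 at 0 °C to methyl (2E,6Z)-8-(diethoxyphosphoryloxy)-6-methyl-2-[(3E,7E)-4,8,12-trimethyltrideca-3,7,11-trien-1-yl]octa-2,6-dienoate F1, the surrogate of the natural diphosphate. F1 is solvolysed at 1 mM in (CF3)2CHOH/H2O 9:1 buffered with 2,6-lutidine at 0–25 °C, where the weakly basic medium spares the tertiary alcohol. The anti hydration product is formed as 12 together with the enantiomer of 12 F2, and preparative supercritical-fluid chromatography on an amylose tris(3,5-dimethylphenylcarbamate) phase delivers 12 for step 6.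

**Step 4.** Primary alkyl pinacol boronates transmetalate slowly, zerovalent palladium can also ionise the allylic acetate, and the hot aqueous base can begin to saponify the methyl ester. The fallback sets out from 7 and comes back at 10. It makes the sp3 partner by hydroboration of a terminal diene and couples it as a much more reactive trialkylborane at room temperature. Compound 7 is oxidised with N-methylmorpholine N-oxide in MeCN to (2E,6E)-farnesal F3. Methylenation with Ph3P=CH2 in THF gives (3E,7E)-4,8,12-trimethyltrideca-1,3,7,11-tetraene F4. The 9-borabicyclo[3.3.1]nonane dimer in THF at 0 °C → rt adds only to the terminal vinyl group, boron at the end carbon, to give 9-[(3E,7E)-4,8,12-trimethyltrideca-3,7,11-trien-1-yl]-9-borabicyclo[3.3.1]nonane F5. F5 is coupled in the same flask with 6 using PdCl2(dppf), AsPh3 and Cs2CO3 in DMF/THF/H2O at rt to give 10, which is carried on to 11 by the methanolysis of step 4.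

**Step 1.** Ozone can also attack the 2,3-olefin and the end point is easy to overshoot, so over-cleavage is the risk. The fallback sets out from 1 and comes back at 3. It replaces direct cleavage by epoxidation and glycol-type cleavage. 3-Chloroperbenzoic acid (1.0 equiv) in CH2Cl2 at 0 °C epoxidises the more electron-rich 6,7-olefin to (2Z)-5-(3,3-dimethyloxiran-2-yl)-3-methylpent-2-en-1-yl acetate F6. H5IO6 in THF/H2O at 0 °C opens and cleaves the epoxide to 3.

## Further compounds

F1 | step 5 | methyl (2E,6Z)-8-(diethoxyphosphoryloxy)-6-methyl-2-[(3E,7E)-4,8,12-trimethyltrideca-3,7,11-trien-1-yl]octa-2,6-dienoate | CCOP(=O)(OCC)OC/C=C(/C)CC/C=C(/C(=O)OC)CC/C=C(\C)CC/C=C(\C)CCC=C(C)C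
F2 | step 5 | enantiomer of 12, methyl (1E,5Z,8S,11E)-8-[(2S)-2-hydroxy-6-methylhept-5-en-2-yl]-5,11-dimethylcyclotetradeca-1,5,11-triene-1-carboxylate | CC(C)=CCC[C@](C)(O)[C@@H]1C/C=C(/C)CC/C=C(/C(=O)OC)CC/C=C(\C)CC1
F3 | step 4 | (2E,6E)-farnesal, (2E,6E)-3,7,11-trimethyldodeca-2,6,10-trienal | O=C/C=C(\C)CC/C=C(\C)CCC=C(C)C
F4 | step 4 | (3E,7E)-4,8,12-trimethyltrideca-1,3,7,11-tetraene | C=C/C=C(\C)CC/C=C(\C)CCC=C(C)C
F5 | step 4 | 9-[(3E,7E)-4,8,12-trimethyltrideca-3,7,11-trien-1-yl]-9-borabicyclo[3.3.1]nonane | CC(C)=CCC/C(C)=C/CC/C(C)=C/CCB1C2CCCC1CCC2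
F6 | step 1 | (2Z)-5-(3,3-dimethyloxiran-2-yl)-3-methylpent-2-en-1-yl acetate | CC(=O)OC/C=C(/C)CCC1OC1(C)C
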